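Slowness is the way in: late in the midnight run both species creep down together, so you can read a rule from that tail.

- midnight: starting material 1.4 M; run made earlier
- flask: starting material 2.8 M; time 1.0 h

midnight run (percent of the starting material charged)

| time / min | target / % | starting material / % |
|---|---|---|
| 0.500 | 12.3 | 57.7 |
| 1.33 | 20.9 | 32.5 |
| 3.00 | 21.9 | 23.6 |
| 8.00 | 16.3 | 19.5 |
| 20.0 | 8.1 | 12.5 |
| 50.0 | 2.5 | 6.4 |

(standard deviation of a reading: 0.3 percentage points)

- a reading or a percentage of target counts all its forms, free or not
- a reading of starting material is of its free form alone

- when, up to 1.0 h, the flask holds most target, in min
- the amount of target, in percent of the starting material charged, at that time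

Let S be the concentration of free starting material, and ρ the target reading over the starting material reading. Take ρ as a straight line, ρ = a + bS, through the midnight readings at 3.00 min and 50.0 min. Read from these two pairs of readings, its slope b is 2.23 M⁻¹, the gain in ρ per molar of free starting material, and a is 0.191.

For S against time, integrate a second-order loss: the reciprocal of S grows in step with time. Now ask which inputs matter. The scatter is small, 1.27% of the starting material reading at 3.00 min. The charge moves the clock little, because the flask's starting reciprocal, 0.357 M⁻¹, is smaller than the midnight gain by 3.00 min, 2.31 M⁻¹. The chosen time does matter. Midnight's gains in the reciprocal, carried to this flask, give 27.2% target at 1.33 min but 13.7% at 3.00 min. The line alone shows no peak, but the midnight target readings at these two times stand higher than those beside them. So I commit to the middle, as a judgement: 2.17 min and 20.5%.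

The forecast says 1.5 min (0.8 min to 3 min) and 24% (17% to 32%), on the ground “Doubling the concentration should roughly halve the timescale”. My time is later.

The flask peaks at 2.22 min with 19.9% target.

    starting material ⇌ target (K = 0.230, k = 0.00570 s⁻¹)
    target ⇌ isomer of the product A (K = 0.440, k = 0.00290 s⁻¹)
    isomer of the product A ⇌ starting material (k = 0.00690 s⁻¹)
    starting material + target ⇌ idle adduct, settled at all times (K = 8.70 M⁻¹)
    2 starting material → homo dimer (k = 0.00360 M⁻¹ s⁻¹)
    target ⇌ isomer of the product B (K = 4.30, k = 0.00110 s⁻¹)

In this flask at that time idle adduct, the resting state of target, stands at 32.1%, counted as two, and free starting material at 17.3%. From that amount the line gives 22.0% target, and the flask holds 19.9%. On the neighbouring flask, the same charge read at 15 min, free starting material stands at 10.1%. There the line gives 8.37% target, and that flask holds 9.07%.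

(The numbers in the tables are simulated with constants of no real substance, noise included.)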